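**Plan**

Ring A is the benzene ring of the 5,7-dihydroxychroman and ring B is the benzene ring of the other chroman.
- Cuts: the pyran fused to ring A is opened (O1–C2 and C4–C4a) back to a 2,4,6-trihydroxyphenyl ketone. Both bonds of the ketone carbon (ring A–C(=O) and C(=O)–CH2) are then cut to an aryl iodide, carbon monoxide and a 2-arylethylborane. Finally the vinyl–aryl bond and the pyran on ring B are cut to 4-bromophenol and isoprene.
- Enabling feature: the ketone carbon is a lone one-carbon unit. On one side it sits on the ring A carbon flanked by the two hydroxyl-bearing carbons (C5 and C7); on the other it carries an unbranched CH2–CH2 tether to C6 of the ring B chroman. It can therefore be delivered as carbon monoxide.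
- Forward order: the ring B chroman is made first, then vinylated and hydroborated. The three-component carbonylative coupling joins the chain to protected ring A. Debenzylation, para-O-propargylation, Claisen rearrangement with cyclisation (pyran on ring A) and hydrogenation finish the route.
- Stereochemistry: the target has no stereocentre and no stereogenic double bond, so none has to be set.

Key step: step 5

Remark: 1,3,5-tris(benzyloxy)benzene, vinylboronic acid pinacol ester and 3-chloro-3-methylbut-1-yne are taken as purchasable.

**Route**

Step 1
Reactants: 1 1,3,5-tris(benzyloxy)benzene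
Product: 2 1,3,5-tris(benzyloxy)-2-iodobenzene
Conditions: NIS (1.05 equiv), MeCN/CH2Cl2, 0 °C to rt, dark
Reagents that add atoms: N-iodosuccinimide, O=C1CCC(=O)N1I
Why: Electrophilic aromatic iodination, in which each of the three equivalent carbons of the central ring is activated by three alkoxy groups far more strongly than any benzyl ring carbon, so one equivalent of reagent should stop at the mono-iodide.

Step 2
Reactants: 3 4-bromophenol; 4 isoprene
Product: 6 6-bromo-2,2-dimethylchroman, via 4-bromo-2-prenylphenol 5 (not isolated)
Conditions: isoprene (1.5 equiv, slow addition), Amberlyst 15, heptane/THF, 65 °C, sealed vessel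
Reagents that add atoms: none
Why: Acid-catalysed Friedel–Crafts prenylation by protonated isoprene is forced ortho to the hydroxyl because bromine blocks the para position, and Markovnikov addition of the phenol oxygen to the trisubstituted alkene of 5 through its tertiary cation (6-endo closure) should then give the 2,2-dimethylchroman.

Step 3
Reactants: 6 6-bromo-2,2-dimethylchroman; 7 4,4,5,5-tetramethyl-2-vinyl-1,3,2-dioxaborolane (vinylboronic acid pinacol ester)
Product: 8 2,2-dimethyl-6-vinylchroman
Conditions: PdCl2(dppf) (3 mol %), K2CO3 (3 equiv), dioxane/H2O, 90 °C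
Reagents that add atoms: none
Why: Suzuki–Miyaura coupling of an aryl bromide with a vinylboronic ester is routine, and the chroman ether is inert to aqueous carbonate.

Step 4
Reactants: 8 2,2-dimethyl-6-vinylchroman
Product: 9 9-[2-(2,2-dimethylchroman-6-yl)ethyl]-9-borabicyclo[3.3.1]nonane
Conditions: 9-BBN (0.5 M in THF, 1.0 equiv), THF, 0 °C to rt; THF then removed under argon and the air-sensitive residue taken up in benzene
Reagents that add atoms: 9-borabicyclo[3.3.1]nonane (9-BBN), B1C2CCCC1CCC2
Why: Anti-Markovnikov hydroboration of a styrene with 9-BBN places boron almost exclusively on the terminal carbon for steric reasons, and the aryl ether does not react.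

Step 5
Reactants: 2 1,3,5-tris(benzyloxy)-2-iodobenzene; 9 9-[2-(2,2-dimethylchroman-6-yl)ethyl]-9-borabicyclo[3.3.1]nonane (1.3 equiv); 10 carbon monoxide
Product: 11 1-[2,4,6-tris(benzyloxy)phenyl]-3-(2,2-dimethylchroman-6-yl)propan-1-one
Conditions: CO (1 atm, balloon), Pd(PPh3)4 (5 mol %), K3PO4 (3 equiv), benzene, rt to 50 °C
Reagents that add atoms: none
Why: Zerovalent palladium inserts into the C–I bond of 2, and the resulting arylpalladium iodide (divalent palladium), crowded by two ortho benzyloxy groups, takes up carbon monoxide by migratory insertion to give the less congested aroyl complex. Phosphate converts borane 9 into a borate that hands over only its primary 2-arylethyl group, since the bicyclic secondary B–C bonds of the 9-BBN cage do not migrate, and reductive elimination from the acyl(alkyl)palladium forms the C(=O)–CH2 bond and returns zerovalent palladium. This is the carbonylative Suzuki–Miyaura coupling of aryl iodides with B-alkyl-9-BBN reagents, a known ketone synthesis, applied here to a di-ortho-alkoxy iodide. No ring closes and no stereocentre is formed. The selectivity needed is ketone over the direct aryl–alkyl coupling product, and the electron-rich, doubly ortho-substituted arylpalladium should secure it because its transmetalation is slow while insertion of carbon monoxide is fast; the symmetric iodide leaves no regiochemical choice.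

Step 6
Reactants: 11 1-[2,4,6-tris(benzyloxy)phenyl]-3-(2,2-dimethylchroman-6-yl)propan-1-one
Product: 12 1-(2,4,6-trihydroxyphenyl)-3-(2,2-dimethylchroman-6-yl)propan-1-one
Conditions: H2 (1 atm), 10% Pd/C, EtOAc/MeOH, rt
Reagents that add atoms: none
Why: Hydrogenolysis of benzyl aryl ethers over palladium on carbon is standard, and the aryl ketone, a vinylogous acid chelated by the two ortho hydroxyls as they are freed, should resist reduction at one atmosphere, as should the dialkyl aryl ether of the ring B chroman.

Step 7
Reactants: 12 1-(2,4,6-trihydroxyphenyl)-3-(2,2-dimethylchroman-6-yl)propan-1-one; 13 3-chloro-3-methylbut-1-yne (1.1 equiv)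
Product: 14 1-[2,6-dihydroxy-4-(2-methylbut-3-yn-2-yloxy)phenyl]-3-(2,2-dimethylchroman-6-yl)propan-1-one
Conditions: CuCl2·2H2O (1 mol %), DBU (1.2 equiv), MeCN, 0 °C
Reagents that add atoms: none
Why: Copper-catalysed propargylic etherification of a phenol with a tertiary propargyl chloride is a known O-alkylation, and the hydroxyl para to the ketone is the most acidic and the only one not held in a hydrogen bond to the carbonyl, so one equivalent of base and electrophile should etherify it alone.

Step 8
Reactants: 14 1-[2,6-dihydroxy-4-(2-methylbut-3-yn-2-yloxy)phenyl]-3-(2,2-dimethylchroman-6-yl)propan-1-one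
Product: 16 1-(5,7-dihydroxy-2,2-dimethyl-2H-chromen-6-yl)-3-(2,2-dimethylchroman-6-yl)propan-1-one, via allenylphenol 15 (not isolated)
Conditions: o-xylene, 140 °C, argon
Reagents that add atoms: none
Why: Aryl propargyl ether Claisen rearrangement ([3,3] shift to either of the two equivalent free ring carbons), enolisation to allenylphenol 15, 1,5-hydrogen shift and oxa-6π electrocyclisation should deliver the 2,2-dimethyl-2H-chromene, in which the former ether oxygen, para to the ketone, becomes the ring oxygen because the neighbouring ortho hydroxyl stays chelated to the carbonyl.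

Step 9
Reactants: 16 1-(5,7-dihydroxy-2,2-dimethyl-2H-chromen-6-yl)-3-(2,2-dimethylchroman-6-yl)propan-1-one
Product: 17 1-(5,7-dihydroxy-2,2-dimethylchroman-6-yl)-3-(2,2-dimethylchroman-6-yl)propan-1-one (CNP0080574.0)
Conditions: H2 (1 atm), 10% Pd/C, EtOAc, rt
Reagents that add atoms: none
Why: Catalytic hydrogenation of the cis-disubstituted styrene-type double bond of a 2H-chromene is fast at one atmosphere, whereas the chelated aryl ketone and both benzene rings should be untouched.

**Compound list**

1 | 1,3,5-tris(benzyloxy)benzene | c1ccc(COc2cc(OCc3ccccc3)cc(OCc3ccccc3)c2)cc1 | starting material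
2 | 1,3,5-tris(benzyloxy)-2-iodobenzene | Ic1c(OCc2ccccc2)cc(OCc2ccccc2)cc1OCc1ccccc1 | intermediate
3 | 4-bromophenol | Oc1ccc(Br)cc1 | starting material
4 | isoprene | C=CC(C)=C | starting material
5 | 4-bromo-2-(3-methylbut-2-enyl)phenol (4-bromo-2-prenylphenol) | CC(C)=CCc1cc(Br)ccc1O | intermediate
6 | 6-bromo-2,2-dimethylchroman | CC1(C)CCc2cc(Br)ccc2O1 | intermediate
7 | 4,4,5,5-tetramethyl-2-vinyl-1,3,2-dioxaborolane | C=CB1OC(C)(C)C(C)(C)O1 | starting material
8 | 2,2-dimethyl-6-vinylchroman | CC1(C)CCc2cc(C=C)ccc2O1 | intermediate
9 | 9-[2-(2,2-dimethylchroman-6-yl)ethyl]-9-borabicyclo[3.3.1]nonane | CC1(C)CCc2cc(CCB3C4CCCC3CCC4)ccc2O1 | intermediate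
10 | carbon monoxide | [C-]#[O+] | starting material
11 | 1-[2,4,6-tris(benzyloxy)phenyl]-3-(2,2-dimethylchroman-6-yl)propan-1-one | CC1(C)CCc2cc(CCC(=O)c3c(OCc4ccccc4)cc(OCc4ccccc4)cc3OCc3ccccc3)ccc2O1 | intermediate
12 | 1-(2,4,6-trihydroxyphenyl)-3-(2,2-dimethylchroman-6-yl)propan-1-one | CC1(C)CCc2cc(CCC(=O)c3c(O)cc(O)cc3O)ccc2O1 | intermediate
13 | 3-chloro-3-methylbut-1-yne | CC(C)(Cl)C#C | starting material
14 | 1-[2,6-dihydroxy-4-(2-methylbut-3-yn-2-yloxy)phenyl]-3-(2,2-dimethylchroman-6-yl)propan-1-one | CC1(C)CCc2cc(CCC(=O)c3c(O)cc(OC(C)(C)C#C)cc3O)ccc2O1 | intermediate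
15 | 1-[2,4,6-trihydroxy-3-(3-methylbuta-1,2-dienyl)phenyl]-3-(2,2-dimethylchroman-6-yl)propan-1-one | CC1(C)CCc2cc(CCC(=O)c3c(O)cc(O)c(C=C=C(C)C)c3O)ccc2O1 | intermediate
16 | 1-(5,7-dihydroxy-2,2-dimethyl-2H-chromen-6-yl)-3-(2,2-dimethylchroman-6-yl)propan-1-one | CC1(C)CCc2cc(CCC(=O)c3c(O)cc4c(c3O)C=CC(C)(C)O4)ccc2O1 | intermediate
17 | 1-(5,7-dihydroxy-2,2-dimethylchroman-6-yl)-3-(2,2-dimethylchroman-6-yl)propan-1-one | CC1(C)CCc2cc(CCC(=O)c3c(O)cc4c(c3O)CCC(C)(C)O4)ccc2O1 | target

**Step count**

Total: 9 steps. Longest linear sequence: 8 steps (steps 2 to 9, from 4-bromophenol); the iodide branch adds step 1.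

**Steps most likely to fail**

Step 5. The crowded, electron-rich iodide may undergo oxidative addition only sluggishly under carbon monoxide, and the alkyl group may couple directly without uptake of carbon monoxide or be lost by protodeboronation. The fallback sets out from bromide 6 and iodide 2 and returns at ketone 11, building the ketone by carbonyl addition and oxidation instead. Bromide 6 would be coupled with allyl alcohol under Heck conditions (Pd(OAc)2, Bu4NCl, NaHCO3, DMF, 90 °C), where β-hydride elimination toward the carbinol carbon and tautomerisation should give 3-(2,2-dimethylchroman-6-yl)propanal F1. Iodide 2 would be converted by iodine–lithium exchange (n-BuLi, THF, −78 °C) into 2,4,6-tris(benzyloxy)phenyllithium F2. Addition of this to the aldehyde should give racemic 1-[2,4,6-tris(benzyloxy)phenyl]-3-(2,2-dimethylchroman-6-yl)propan-1-ol F3. Dess–Martin oxidation in CH2Cl2 would remove the transient stereocentre and give 11.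

Step 7. The ambident phloroglucinol anion may be alkylated at carbon or at more than one oxygen, and the chelating triol may bind the copper catalyst. The fallback sets out from triol 12 and returns at chromene 16, bypassing ether 14 and step 8. The triol would be condensed with 3-methylbut-2-enal in the presence of ethylenediammonium diacetate in hot xylene. Condensation at the free ring carbon followed by oxa-6π electrocyclisation should give the chromene directly, with no new isolated compound (F0). Closure through an oxygen ortho to the ketone would compete, so the two modes of closure would have to be separated by chromatography.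

Step 2. The bromine-deactivated phenol may be alkylated only slowly, while isoprene oligomerises or a second prenyl unit is introduced. The fallback sets out from 4-bromophenol 3 and chloride 13 and returns at bromochroman 6, building the pyran by the propargyl ether route. Phenol 3 would be etherified with 13 (CuCl2·2H2O, DBU, MeCN, 0 °C) to 1-bromo-4-(2-methylbut-3-yn-2-yloxy)benzene F4. Heating in N,N-diethylaniline (Claisen rearrangement, 1,5-hydrogen shift, electrocyclisation) should give 6-bromo-2,2-dimethyl-2H-chromene F5. Its double bond would be saturated with H2 over RhCl(PPh3)3 in benzene/ethanol, which leaves the aryl bromide intact, to give 6.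

**Further compounds**

F1 | step 5 | 3-(2,2-dimethylchroman-6-yl)propanal | CC1(C)CCc2cc(CCC=O)ccc2O1
F2 | step 5 | 2,4,6-tris(benzyloxy)phenyllithium | [Li]c1c(OCc2ccccc2)cc(OCc2ccccc2)cc1OCc1ccccc1
F3 | step 5 | 1-[2,4,6-tris(benzyloxy)phenyl]-3-(2,2-dimethylchroman-6-yl)propan-1-ol (racemic) | CC1(C)CCc2cc(CCC(O)c3c(OCc4ccccc4)cc(OCc4ccccc4)cc3OCc3ccccc3)ccc2O1
F0 | step 7 | none | none
F4 | step 2 | 1-bromo-4-(2-methylbut-3-yn-2-yloxy)benzene | CC(C)(C#C)Oc1ccc(Br)cc1
F5 | step 2 | 6-bromo-2,2-dimethyl-2H-chromene | CC1(C)C=Cc2cc(Br)ccc2O1
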